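**Retrosynthetic overview**
- The target is cut at the second pyranone (annulated last on a free phenol by ortho-formylation and a ketenylidene ylide) and at the E styryl alkene (Horner–Wadsworth–Emmons), giving a C1-quaternary lactol and diethyl (5,7-dimethoxycoumarin-8-yl)methylphosphonate made from citropten.
- The lactol comes from a cis-fused methyl lactone, and that from a nitro allylsilane lactone by protodesilylation with allylic shift, radical denitration and enolate methylation.
- Feature: with the cyclohexene numbered C1 (quaternary: methyl, styryl), C2, C3 (CH2), C4 (methyl-bearing alkene carbon), C5 (alkene CH), C6 (CH–aryl), the C1–C6 bond carries the aryl group and the styryl carbon cis, so it is the C3–C4 bond of a coumarin whose C2 carbonyl becomes the styryl CH. The carbocycle is therefore made by [4+2] cycloaddition of 5,7-dimethoxy-3-nitrocoumarin with (E)-2-methyl-1-trimethylsilylbuta-1,3-diene (bonds C1–C2 and C5–C6); nitro holds the place of the C1 methyl and silicon at C5 moves the alkene from C3=C4 to C4=C5.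
- Ring order: benzopyranone of the dienophile (Knoevenagel), carbocycle (cycloaddition), lactone opened, pyranone of the right-hand coumarin last; the left-hand coumarin arrives intact.

Key step: step 6

Assumption: Friedel–Crafts formylation of 5,7-dimethoxycoumarin is taken to occur at C8 (para to the 5-methoxy group and less hindered than C6, which lies between two methoxy groups); the position is to be confirmed by NOE on the aldehyde from step 11 before it is carried on.

Numbering note: in the tricyclic lactones (6H-benzo[c]chromen-6-one numbering) ring carbons C1, C2, C3, C4, C5, C6 of the cyclohexene are C6a, C7, C8, C9, C10, C10a.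

Step 1
Reactants: 1 2-hydroxy-4,6-dimethoxybenzaldehyde; 2 ethyl nitroacetate
Product: 3 5,7-dimethoxy-3-nitro-2H-chromen-2-one
Conditions: piperidine (0.1 equiv), AcOH (0.2 equiv), toluene, reflux, Dean–Stark
Reagents that add atoms: none
Why: Knoevenagel condensation of the aldehyde with the doubly activated methylene of 2, followed by lactonisation of the ortho phenol onto the ethyl ester, is the standard entry to 3-nitrocoumarins and leaves the methoxy groups untouched.

Step 2
Reactants: 4 prop-2-yn-1-ol
Product: 6 (E)-3-iodo-2-methylprop-2-en-1-ol, via alkenylalane 5 (not isolated)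
Conditions: Me3Al (3 equiv), Cp2ZrCl2 (0.25 equiv), CH2Cl2, 0 °C to rt; then I2 (1.2 equiv), THF, −30 to 0 °C
Reagents that add atoms: trimethylaluminium, C[Al](C)C; iodine, II
Why: Negishi zirconium-catalysed carboalumination adds methyl and aluminium syn across the alkyne with methyl at the internal carbon, and iodinolysis of the alkenyl–aluminium bond with retention fixes the E geometry (iodine cis to methyl).

Step 3
Reactants: 6 (E)-3-iodo-2-methylprop-2-en-1-ol
Product: 9 (E)-2-methyl-3-(trimethylsilyl)prop-2-en-1-ol, via dilithio alkoxide 7 (not isolated), via bis-silyl ether 8 (not isolated)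
Conditions: t-BuLi (3.1 equiv), Et2O, −78 °C; Me3SiCl (2.5 equiv), −78 °C to rt; then 1 M HCl, 0 °C, 10 min
Reagents that add atoms: chlorotrimethylsilane, C[Si](C)(C)Cl
Why: Iodine–lithium exchange on the lithium alkoxide and silylation of the configurationally stable alkenyllithium go with retention of geometry, and the oxygen-bound silyl group is hydrolysed in the brief acidic work-up while the vinylsilane survives.

Step 4
Reactants: 9 (E)-2-methyl-3-(trimethylsilyl)prop-2-en-1-ol
Product: 10 (E)-2-methyl-3-(trimethylsilyl)prop-2-enal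
Conditions: MnO2 (15 equiv), CH2Cl2, rt
Reagents that add atoms: none
Why: Manganese dioxide oxidises the allylic alcohol selectively to the enal without affecting the vinylsilane or the alkene geometry.

Step 5
Reactants: 10 (E)-2-methyl-3-(trimethylsilyl)prop-2-enal
Product: 11 (E)-trimethyl(2-methylbuta-1,3-dien-1-yl)silane
Conditions: Ph3PCH3Br (1.3 equiv), KOt-Bu (1.25 equiv), Et2O, 0 °C; then 10, 0 °C to rt; pentane filtration, distillation
Reagents that add atoms: methyltriphenylphosphonium bromide, C[P+](c1ccccc1)(c1ccccc1)c1ccccc1.[Br-]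
Why: Wittig methylenation of the enal by 1,2-addition of the non-stabilised ylide gives the terminal alkene and leaves the trisubstituted vinylsilane and its E geometry unchanged.

Step 6
Reactants: 3 5,7-dimethoxy-3-nitro-2H-chromen-2-one; 11 (E)-trimethyl(2-methylbuta-1,3-dien-1-yl)silane
Product: 12 (6aR,10aS)-1,3-dimethoxy-9-methyl-6a-nitro-10-(trimethylsilyl)-6a,7,10,10a-tetrahydro-6H-benzo[c]chromen-6-one (cis-fused; silyl carbon C10 as either epimer)
Conditions: 1,1'-(trans-cyclohexane-1,2-diyl)bis{3-[3,5-bis(trifluoromethyl)phenyl]thiourea} (20 mol %, the enantiomer that delivers 12), 11 (3 equiv), toluene (1 M), 4 Å molecular sieves, −20 °C to rt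
Reagents that add atoms: none
Why: Proposed new method: the two thiourea units of the catalyst are expected to hold the nitro group and the lactone carbonyl of 3 by double N–H···O bonds, lowering the LUMO of the C3=C4 bond enough for a concerted but asynchronous normal-demand [4+2] cycloaddition with 11 at or below room temperature, where the uncatalysed reaction of this donor-substituted nitrocoumarin should be slow. The closest known reaction types are thermal Diels–Alder reactions of 3-nitrocoumarins with isoprene and 2,3-dimethylbutadiene, thiourea-accelerated cycloadditions of nitroalkenes, and enantioselective annulations of 3-nitrocoumarins under chiral hydrogen-bond-donor catalysis; an enantioselective cycloaddition with a 1-silyl diene is not among them. The carbocycle is closed by intermolecular [4+2] cycloaddition across the coumarin 3,4-bond, forming C1–C2 and C5–C6 suprafacially on both partners, so the lactone can only come out cis-fused. C1 and C6 are thus set relative to each other by the geometry of the ring alkene and in the absolute sense by the catalyst, which must leave open the face leading to (6aR,10aS)-12; the catalyst enantiomer is chosen after the first run, and the configuration at the silyl carbon does not matter because that centre becomes sp2 in step 7. The regiochemistry needed is bonding of the silyl-bearing diene terminus to coumarin C4, the carbon with the larger LUMO coefficient: the 2-methyl group makes that terminus the more nucleophilic one, and the positive charge building up at the methyl-bearing carbon in the asynchronous transition state is also beta to silicon. The main threats are the peri 5-methoxy group next to the forming C5–C6 bond and loss of HNO2 from the adduct, which is why no amine base is present.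

Step 7
Reactants: 12 (6aR,10aS)-1,3-dimethoxy-9-methyl-6a-nitro-10-(trimethylsilyl)-6a,7,10,10a-tetrahydro-6H-benzo[c]chromen-6-one
Product: 13 (6aR,10aS)-1,3-dimethoxy-9-methyl-6a-nitro-6a,7,8,10a-tetrahydro-6H-benzo[c]chromen-6-one
Conditions: CF3CO2H (3 equiv), CH2Cl2, 0 °C, 30 min
Reagents that add atoms: none
Why: Protodesilylation of an allylsilane is an SE2' process in which the proton adds at C3, the cation at C4 is stabilised by the C5–Si bond and silicon leaves from C5, so the alkene ends at C4=C5 for both C5 epimers; the reaction is kept cold and short so that the product alkene is not re-protonated.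

Step 8
Reactants: 13 (6aR,10aS)-1,3-dimethoxy-9-methyl-6a-nitro-6a,7,8,10a-tetrahydro-6H-benzo[c]chromen-6-one
Product: 14 (10aR)-1,3-dimethoxy-9-methyl-6a,7,8,10a-tetrahydro-6H-benzo[c]chromen-6-one (C6a epimers; cis-fused expected to predominate)
Conditions: Bu3SnH (1.5 equiv), 2,2'-azobis(2-methylpropionitrile) (0.2 equiv), toluene, 90 °C
Reagents that add atoms: none
Why: Radical denitration of a tertiary alpha-nitro ester: the stannyl radical adds to the nitro group, the alpha-carbonyl radical at C1 forms by loss of tributyltin nitrite and abstracts hydrogen from Bu3SnH, and the C1 configuration is of no consequence because C1 becomes an enolate carbon in step 9.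

Step 9
Reactants: 14 (10aR)-1,3-dimethoxy-9-methyl-6a,7,8,10a-tetrahydro-6H-benzo[c]chromen-6-one
Product: 16 (6aS,10aS)-1,3-dimethoxy-6a,9-dimethyl-6a,7,8,10a-tetrahydro-6H-benzo[c]chromen-6-one, via lithium enolate 15 (not isolated)
Conditions: LiN(i-Pr)2 (1.2 equiv), THF, −78 °C; MeI (3 equiv), −78 to −40 °C
Reagents that add atoms: iodomethane, CI
Why: Alkylation of the ring-fusion lactone enolate: the peri methoxy group pushes C5 of the carbocycle out of the enolate plane on one face, so MeI should approach from the other face, syn to the C6 hydrogen, giving the cis-fused lactone (methyl trans to aryl) as is usual for angular alkylation of fused enolates.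

Step 10
Reactants: 16 (6aS,10aS)-1,3-dimethoxy-6a,9-dimethyl-6a,7,8,10a-tetrahydro-6H-benzo[c]chromen-6-one
Product: 17 (6aS,10aS)-1,3-dimethoxy-6a,9-dimethyl-6a,7,8,10a-tetrahydro-6H-benzo[c]chromen-6-ol (lactol; both anomers)
Conditions: i-Bu2AlH (1.2 equiv), CH2Cl2, −78 °C; MeOH, then aqueous potassium sodium tartrate
Reagents that add atoms: none
Why: Partial reduction of the aryl lactone with i-Bu2AlH at −78 °C should stop at the lactol because the tetrahedral aluminate persists at that temperature, and neither the alkene, the methyl ethers nor the two ring stereocentres are touched.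

Step 11
Reactants: 18 citropten (5,7-dimethoxy-2H-chromen-2-one)
Product: 20 5,7-dimethoxy-2-oxo-2H-chromene-8-carbaldehyde, via chloro ether 19 (not isolated)
Conditions: Cl2CHOMe (1.5 equiv), TiCl4 (2.2 equiv), CH2Cl2, 0 °C to rt; then ice-cold 1 M HCl
Reagents that add atoms: dichloromethyl methyl ether, COC(Cl)Cl; water, O
Why: Rieche formylation (Friedel–Crafts reaction with the dichloromethyl methyl ether–TiCl4 complex, then hydrolysis) should occur at C8, which is para to the 5-methoxy group, ortho to the 7-methoxy group and less hindered than C6, and stops after one substitution because the aldehyde deactivates the ring.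

Step 12
Reactants: 20 5,7-dimethoxy-2-oxo-2H-chromene-8-carbaldehyde
Product: 21 8-(hydroxymethyl)-5,7-dimethoxy-2H-chromen-2-one
Conditions: NaBH4 (0.5 equiv), THF–MeOH (4:1), 0 °C
Reagents that add atoms: none
Why: Borohydride reduction of the aryl aldehyde is much faster than attack on the electron-rich coumarin lactone or its conjugated alkene.

Step 13
Reactants: 21 8-(hydroxymethyl)-5,7-dimethoxy-2H-chromen-2-one
Product: 22 8-(bromomethyl)-5,7-dimethoxy-2H-chromen-2-one
Conditions: PBr3 (0.4 equiv), CH2Cl2, 0 °C; used without storage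
Reagents that add atoms: phosphorus tribromide, BrP(Br)Br
Why: PBr3 converts the activated benzylic alcohol into the bromide by displacement of its phosphite ester under conditions that leave the lactone intact.

Step 14
Reactants: 22 8-(bromomethyl)-5,7-dimethoxy-2H-chromen-2-one
Product: 23 diethyl [(5,7-dimethoxy-2-oxo-2H-chromen-8-yl)methyl]phosphonate
Conditions: P(OEt)3 (3 equiv), toluene, 110 °C
Reagents that add atoms: triethyl phosphite, CCOP(OCC)OCC
Why: Michaelis–Arbuzov reaction of the benzylic bromide with triethyl phosphite gives the phosphonate with loss of bromoethane.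

Step 15
Reactants: 17 (6aS,10aS)-1,3-dimethoxy-6a,9-dimethyl-6a,7,8,10a-tetrahydro-6H-benzo[c]chromen-6-ol; 23 diethyl [(5,7-dimethoxy-2-oxo-2H-chromen-8-yl)methyl]phosphonate
Product: 24 2-[(1R,6R)-6-[(E)-2-(5,7-dimethoxy-2-oxo-2H-chromen-8-yl)ethenyl]-3,6-dimethylcyclohex-2-en-1-yl]-3,5-dimethoxyphenol
Conditions: 23 (2 equiv), NaN(SiMe3)2 (3 equiv), THF, −78 °C to 40 °C
Reagents that add atoms: none
Why: Horner–Wadsworth–Emmons olefination in which base opens the lactol to the sodium phenoxide aldehyde and reversible addition of the benzylic phosphonate anion to this alpha-quaternary aldehyde followed by syn-elimination should give the E alkene, the ring stereocentres carrying no acidic hydrogen.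

Step 16
Reactants: 24 2-[(1R,6R)-6-[(E)-2-(5,7-dimethoxy-2-oxo-2H-chromen-8-yl)ethenyl]-3,6-dimethylcyclohex-2-en-1-yl]-3,5-dimethoxyphenol
Product: 26 3-[(1R,6R)-6-[(E)-2-(5,7-dimethoxy-2-oxo-2H-chromen-8-yl)ethenyl]-3,6-dimethylcyclohex-2-en-1-yl]-2-hydroxy-4,6-dimethoxybenzaldehyde, via salicyl alcohol 25 (not isolated)
Conditions: MgCl2 (3 equiv), Et3N (6 equiv), (CH2O)n (8 equiv), THF, reflux; then 1 M HCl
Reagents that add atoms: paraformaldehyde (as formaldehyde), C=O
Why: Magnesium-mediated ortho-formylation (Casnati–Skattebøl) delivers formaldehyde within the magnesium phenoxide chelate to the only free position ortho to the phenol and a second formaldehyde oxidises the benzylic alkoxide to the aldehyde, so the position between the two methoxy groups is not attacked.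

Step 17
Reactants: 26 3-[(1R,6R)-6-[(E)-2-(5,7-dimethoxy-2-oxo-2H-chromen-8-yl)ethenyl]-3,6-dimethylcyclohex-2-en-1-yl]-2-hydroxy-4,6-dimethoxybenzaldehyde
Product: 28 8-[(1R,6R)-6-[(E)-2-(5,7-dimethoxy-2-oxo-2H-chromen-8-yl)ethenyl]-3,6-dimethylcyclohex-2-en-1-yl]-5,7-dimethoxy-2H-chromen-2-one (CNP0164660.2), via ester ylide 27 (not isolated)
Conditions: Ph3P=C=C=O (1.3 equiv), toluene, 100 °C
Reagents that add atoms: (triphenylphosphoranylidene)ketene, O=C=C=P(c1ccccc1)(c1ccccc1)c1ccccc1
Why: The phenol adds to the cumulated Bestmann ylide to give the aryl ester of a stabilised ylide, which closes the pyranone by intramolecular Wittig reaction with the ortho aldehyde under neutral conditions that affect neither alkene nor the two stereocentres.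

**Compound list**
1 | 2-hydroxy-4,6-dimethoxybenzaldehyde | COc1cc(O)c(C=O)c(OC)c1 | starting material
2 | ethyl nitroacetate | CCOC(=O)C[N+](=O)[O-] | starting material
3 | 5,7-dimethoxy-3-nitro-2H-chromen-2-one | COc1cc(OC)c2cc([N+](=O)[O-])c(=O)oc2c1 | intermediate
4 | prop-2-yn-1-ol | C#CCO | starting material
5 | (E)-[3-(dimethylalumanyloxy)-2-methylprop-1-en-1-yl]dimethylalumane | C[Al](C)/C=C(\C)CO[Al](C)C | intermediate
6 | (E)-3-iodo-2-methylprop-2-en-1-ol | I/C=C(\C)CO | intermediate
7 | lithium (E)-3-lithio-2-methylprop-2-en-1-olate | [Li]/C=C(\C)CO[Li] | intermediate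
8 | (E)-trimethyl[2-methyl-3-(trimethylsilyloxy)prop-1-en-1-yl]silane | C[Si](C)(C)/C=C(\C)CO[Si](C)(C)C | intermediate
9 | (E)-2-methyl-3-(trimethylsilyl)prop-2-en-1-ol | C[Si](C)(C)/C=C(\C)CO | intermediate
10 | (E)-2-methyl-3-(trimethylsilyl)prop-2-enal | C[Si](C)(C)/C=C(\C)C=O | intermediate
11 | (E)-trimethyl(2-methylbuta-1,3-dien-1-yl)silane | C=C/C(C)=C/[Si](C)(C)C | intermediate
12 | (6aR,10aS)-1,3-dimethoxy-9-methyl-6a-nitro-10-(trimethylsilyl)-6a,7,10,10a-tetrahydro-6H-benzo[c]chromen-6-one, cis-fused, C10 either epimer | O=C2[C@@]1([N+](=O)[O-])CC=C(C)C([Si](C)(C)C)[C@H]1c1c(OC)cc(OC)cc1O2 | intermediate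
13 | (6aR,10aS)-1,3-dimethoxy-9-methyl-6a-nitro-6a,7,8,10a-tetrahydro-6H-benzo[c]chromen-6-one | O=C2[C@@]1([N+](=O)[O-])CCC(C)=C[C@H]1c1c(OC)cc(OC)cc1O2 | intermediate
14 | (10aR)-1,3-dimethoxy-9-methyl-6a,7,8,10a-tetrahydro-6H-benzo[c]chromen-6-one, C6a epimers | O=C2C1CCC(C)=C[C@H]1c1c(OC)cc(OC)cc1O2 | intermediate
15 | lithium enolate of 14 (lithium (10aS)-1,3-dimethoxy-9-methyl-8,10a-dihydro-7H-benzo[c]chromen-6-olate) | [Li]OC1=C2CCC(C)=C[C@H]2c2c(OC)cc(OC)cc2O1 | intermediate
16 | (6aS,10aS)-1,3-dimethoxy-6a,9-dimethyl-6a,7,8,10a-tetrahydro-6H-benzo[c]chromen-6-one, cis-fused | O=C2[C@@]1(C)CCC(C)=C[C@H]1c1c(OC)cc(OC)cc1O2 | intermediate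
17 | (6aS,10aS)-1,3-dimethoxy-6a,9-dimethyl-6a,7,8,10a-tetrahydro-6H-benzo[c]chromen-6-ol, both anomers | OC2[C@@]1(C)CCC(C)=C[C@H]1c1c(OC)cc(OC)cc1O2 | intermediate
18 | citropten (5,7-dimethoxy-2H-chromen-2-one) | COc1cc(OC)c2ccc(=O)oc2c1 | starting material
19 | 8-[chloro(methoxy)methyl]-5,7-dimethoxy-2H-chromen-2-one | COc1cc(OC)c2ccc(=O)oc2c1C(Cl)OC | intermediate
20 | 5,7-dimethoxy-2-oxo-2H-chromene-8-carbaldehyde | COc1cc(OC)c2ccc(=O)oc2c1C=O | intermediate
21 | 8-(hydroxymethyl)-5,7-dimethoxy-2H-chromen-2-one | COc1cc(OC)c2ccc(=O)oc2c1CO | intermediate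
22 | 8-(bromomethyl)-5,7-dimethoxy-2H-chromen-2-one | COc1cc(OC)c2ccc(=O)oc2c1CBr | intermediate
23 | diethyl [(5,7-dimethoxy-2-oxo-2H-chromen-8-yl)methyl]phosphonate | CCOP(=O)(OCC)Cc1c(OC)cc(OC)c2ccc(=O)oc12 | intermediate
24 | 2-[(1R,6R)-6-[(E)-2-(5,7-dimethoxy-2-oxo-2H-chromen-8-yl)ethenyl]-3,6-dimethylcyclohex-2-en-1-yl]-3,5-dimethoxyphenol | COc1cc(OC)c2ccc(=O)oc2c1/C=C/[C@@]1(C)CCC(C)=C[C@H]1c1c(OC)cc(OC)cc1O | intermediate
25 | 2-[(1R,6R)-6-[(E)-2-(5,7-dimethoxy-2-oxo-2H-chromen-8-yl)ethenyl]-3,6-dimethylcyclohex-2-en-1-yl]-6-(hydroxymethyl)-3,5-dimethoxyphenol | COc1cc(OC)c2ccc(=O)oc2c1/C=C/[C@@]1(C)CCC(C)=C[C@H]1c1c(OC)cc(OC)c(CO)c1O | intermediate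
26 | 3-[(1R,6R)-6-[(E)-2-(5,7-dimethoxy-2-oxo-2H-chromen-8-yl)ethenyl]-3,6-dimethylcyclohex-2-en-1-yl]-2-hydroxy-4,6-dimethoxybenzaldehyde | COc1cc(OC)c2ccc(=O)oc2c1/C=C/[C@@]1(C)CCC(C)=C[C@H]1c1c(OC)cc(OC)c(C=O)c1O | intermediate
27 | aryl (triphenylphosphoranylidene)acetate of 26 (ester ylide on the phenol oxygen) | COc1cc(OC)c2ccc(=O)oc2c1/C=C/[C@@]1(C)CCC(C)=C[C@H]1c1c(OC)cc(OC)c(C=O)c1OC(=O)C=P(c1ccccc1)(c1ccccc1)c1ccccc1 | intermediate
28 | 8-[(1R,6R)-6-[(E)-2-(5,7-dimethoxy-2-oxo-2H-chromen-8-yl)ethenyl]-3,6-dimethylcyclohex-2-en-1-yl]-5,7-dimethoxy-2H-chromen-2-one | COc1cc(OC)c2ccc(=O)oc2c1/C=C/[C@@]1(C)CCC(C)=C[C@H]1c1c(OC)cc(OC)c2ccc(=O)oc12 | target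

**Step count**
Total: 17 steps. Longest linear sequence: 12 steps (steps 2 to 10, then 15, 16 and 17, from prop-2-yn-1-ol).

**Steps most likely to fail**

Step 6 (bears the new-method label). The catalyst may accelerate the cycloaddition of this donor-deactivated nitrocoumarin too little or shield its faces poorly, so that conversion or enantiomeric purity falls short. The fallback sets out from 3 and 11 and uses the known thermal reactivity of 3-nitrocoumarins toward methylbutadienes: heating the two without catalyst (toluene, sealed tube, 100–110 °C) should give the racemic cis-fused adduct F1. Treatment with CF3CO2H as in step 7 converts it into the racemic nitro lactone F2. Preparative chromatography on a chiral stationary phase (cellulose tris(3,5-dimethylphenylcarbamate)) then separates 13, where the route is rejoined, from the (6aS,10aR) antipode F3.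

Step 9. Methyl iodide may approach the fused enolate from the face of the carbocycle and give the trans-fused epimer, or the aryl ester enolate may open by a ketene pathway. The fallback sets out from 14 and alkylates a monocyclic ester instead, where the electrophile reliably enters anti to the bulky aryl group on the neighbouring carbon. K2CO3 in MeOH opens the lactone to the hydroxy ester F4, and t-BuMe2SiCl with imidazole in DMF gives the silyl ether F5. LiN(i-Pr)2 then MeI at −78 °C should give the quaternary ester F6 with methyl trans to aryl. Bu4NF frees the phenol ester F7, which is closed with catalytic TsOH in warm toluene to 16, where the route is rejoined.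

Step 15. Addition of the phosphonate anion to the hindered alpha-quaternary aldehyde, which is present only through ring opening of the lactolate, may be slow, and the E selectivity may be incomplete. The fallback sets out from 17 and forms the aryl–alkene bond by a Heck reaction instead. Wittig methylenation (Ph3PCH3Br, KOt-Bu, THF, reflux) gives the vinyl phenol F8. Citropten 18 is iodinated at C8 (N-iodosuccinimide, CF3CO2H, MeCN) to 8-iodo-5,7-dimethoxycoumarin F9. Coupling of F8 with F9 (Pd(OAc)2, P(o-tol)3, Et3N, DMF, 100 °C) arylates the terminal alkene carbon; because the neighbouring carbon is quaternary, beta-hydride elimination can only give the E styrene 24, where the route is rejoined.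

**Further compounds**
F1 | step 6 | racemic cis-fused 1,3-dimethoxy-9-methyl-6a-nitro-10-(trimethylsilyl)-6a,7,10,10a-tetrahydro-6H-benzo[c]chromen-6-one (both enantiomers, C10 either epimer) | O=C2[C@@]1([N+](=O)[O-])CC=C(C)C([Si](C)(C)C)[C@H]1c1c(OC)cc(OC)cc1O2.O=C2[C@]1([N+](=O)[O-])CC=C(C)C([Si](C)(C)C)[C@@H]1c1c(OC)cc(OC)cc1O2
F2 | step 6 | racemic cis-fused 1,3-dimethoxy-9-methyl-6a-nitro-6a,7,8,10a-tetrahydro-6H-benzo[c]chromen-6-one | O=C2[C@@]1([N+](=O)[O-])CCC(C)=C[C@H]1c1c(OC)cc(OC)cc1O2.O=C2[C@]1([N+](=O)[O-])CCC(C)=C[C@@H]1c1c(OC)cc(OC)cc1O2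
F3 | step 6 | (6aS,10aR)-1,3-dimethoxy-9-methyl-6a-nitro-6a,7,8,10a-tetrahydro-6H-benzo[c]chromen-6-one | O=C2[C@]1([N+](=O)[O-])CCC(C)=C[C@@H]1c1c(OC)cc(OC)cc1O2
F4 | step 9 | methyl (2R)-2-(2-hydroxy-4,6-dimethoxyphenyl)-4-methylcyclohex-3-ene-1-carboxylate, C1 epimers | COC(=O)C1CCC(C)=C[C@H]1c1c(OC)cc(OC)cc1O
F5 | step 9 | methyl (2R)-2-[2-(tert-butyldimethylsilyloxy)-4,6-dimethoxyphenyl]-4-methylcyclohex-3-ene-1-carboxylate, C1 epimers | COC(=O)C1CCC(C)=C[C@H]1c1c(OC)cc(OC)cc1O[Si](C)(C)C(C)(C)C
F6 | step 9 | methyl (1S,2S)-2-[2-(tert-butyldimethylsilyloxy)-4,6-dimethoxyphenyl]-1,4-dimethylcyclohex-3-ene-1-carboxylate | COC(=O)[C@@]1(C)CCC(C)=C[C@H]1c1c(OC)cc(OC)cc1O[Si](C)(C)C(C)(C)C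
F7 | step 9 | methyl (1S,2S)-2-(2-hydroxy-4,6-dimethoxyphenyl)-1,4-dimethylcyclohex-3-ene-1-carboxylate | COC(=O)[C@@]1(C)CCC(C)=C[C@H]1c1c(OC)cc(OC)cc1O
F8 | step 15 | 2-[(1R,6R)-6-ethenyl-3,6-dimethylcyclohex-2-en-1-yl]-3,5-dimethoxyphenol | C=C[C@@]1(C)CCC(C)=C[C@H]1c1c(OC)cc(OC)cc1O
F9 | step 15 | 8-iodo-5,7-dimethoxy-2H-chromen-2-one | COc1cc(OC)c2ccc(=O)oc2c1I
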